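**Plan**

- Retrosynthetic cuts, in this order: the C8–O ester bond (side chain), C11=C13 (methylenation), C9–C10 (closure of the ten-membered ring), the C8–B and C9–B bonds (both from a vinyl group on C7), C7–C8 (vinyl added to a butenolide), C6–C7 (alkynylation of an enal) and C1=C10 (α-iodo Wittig).
- Forward: geranyl acetate gives the (2E,6Z)-iodo-enal (C1–C6, C10, C14, C15). Methyl propiolate adds C7, C11 and C12, the C4–C5 epoxide is installed, and the γ-lactone (ring B) closes. A vinyl group adds C8 and C9. The ten-membered carbocycle (ring A) closes last at C9–C10, followed by C13 and the ester.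
- Enabling feature: C9 is a CH2 lying between the C8 carbinol carbon and the Z-trisubstituted C1=C10 alkene. C8–C9 can therefore be carried as a vicinal bis(boronate), with boron on C8 as a masked hydroxyl (removed by oxidation in step 12), and C10 as a Z-alkenyl iodide. The trans-fused lactone O–C6–C7–C11–C12 and the C4–C5 epoxide are already in place and bend the chain.
- Stereochemistry: C6 from a catalyst-controlled alkynylation; C4/C5 from a hydroxyl-directed threo epoxidation (A1,3 strain from C15); C7 trans to C6 by conjugate addition; C8 from a catalyst-controlled diboration; Z C1=C10 from the α-iodo Wittig and E C4=C5 from geraniol, both carried through unchanged.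

Key step: step 11

Remark: C1–C15 are the germacrane locants of the target (C6 lactone carbinol, C7, C8 acyloxy carbon, C9 CH2, C10 methyl-bearing alkene carbon, C4/C5 epoxide, C11–C13 lactone carbons).

Assumption: in the catalyst-controlled step 6 the catalyst antipode named is taken to give the configuration drawn; if the sense of induction is the opposite one, the other antipode is used and nothing else changes. In step 10 the catalyst enantiomer (or pseudo-enantiomer) is taken to be the one that delivers the drawn configuration.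

**Route**

Step 1
Reactants: 1 geranyl acetate
Product: 2 (2E)-5-(3,3-dimethyloxiran-2-yl)-3-methylpent-2-en-1-yl acetate (racemic at the oxirane CH)
Conditions: mCPBA (1.0 equiv), NaHCO3, CH2Cl2, 0 °C
Reagents that add atoms: 3-chloroperoxybenzoic acid (mCPBA) OOC(=O)c1cccc(Cl)c1
Why: Prilezhaev epoxidation should take the electron-richer remote 6,7-alkene rather than the 2,3-alkene deactivated by the allylic acetate; the new stereocentre is racemic and is destroyed in step 2.

Step 2
Reactants: 2 (2E)-5-(3,3-dimethyloxiran-2-yl)-3-methylpent-2-en-1-yl acetate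
Product: 3 (2E)-3-methyl-6-oxohex-2-en-1-yl acetate
Conditions: HIO4·2H2O, THF/H2O, 0 °C
Reagents that add atoms: none
Why: Periodic acid should hydrolyse the epoxide and cleave the glycol in one pot (oxidative glycol cleavage), giving the C1 aldehyde and leaving the allylic acetate and its E alkene untouched.

Step 3
Reactants: 3 (2E)-3-methyl-6-oxohex-2-en-1-yl acetate; 4 ethyltriphenylphosphonium iodide
Product: 6 (2E,6Z)-7-iodo-3-methylocta-2,6-dien-1-yl acetate, via (1-iodoethyl)triphenylphosphonium iodide 5 (not isolated)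
Conditions: 4, n-BuLi, THF, rt; I2, −78 °C; NaN(SiMe3)2, −20 °C; then 3, −78 to −20 °C
Reagents that add atoms: iodine II
Why: Stork–Zhao–Wittig olefination with the non-stabilised α-iodo ylide should pass through the kinetic cis-oxaphosphetane and give the Z iodoalkene (iodine cis to the chain), which fixes the later C1=C10 geometry.

Step 4
Reactants: 6 (2E,6Z)-7-iodo-3-methylocta-2,6-dien-1-yl acetate
Product: 7 (2E,6Z)-7-iodo-3-methylocta-2,6-dien-1-ol
Conditions: K2CO3 (cat.), MeOH, rt
Reagents that add atoms: none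
Why: Base-catalysed transesterification (methanolysis) should remove the acetate without touching the alkenyl iodide.

Step 5
Reactants: 7 (2E,6Z)-7-iodo-3-methylocta-2,6-dien-1-ol
Product: 8 (2E,6Z)-7-iodo-3-methylocta-2,6-dienal
Conditions: TEMPO (10 mol%), PhI(OAc)2, CH2Cl2, rt
Reagents that add atoms: none
Why: The oxoammonium-mediated (TEMPO/PhI(OAc)2) oxidation of allylic alcohols should give the enal without E/Z isomerisation of the C4=C5 alkene.

Step 6
Reactants: 8 (2E,6Z)-7-iodo-3-methylocta-2,6-dienal; 9 methyl propiolate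
Product: 10 methyl (4R,5E,9Z)-4-hydroxy-10-iodo-6-methylundeca-5,9-dien-2-ynoate
Conditions: Me2Zn (3 equiv), (S,S)-ProPhenol (10 mol%), Ph3P=O (20 mol%), toluene, 0 °C; aq NH4Cl
Reagents that add atoms: none
Why: Catalytic asymmetric alkynylation of an enal by the dinuclear zinc–ProPhenol alkynylide should form C6–C7 and set the C6 carbinol by catalyst control (R here; it becomes 6S of the target once C5 carries oxygen).

Step 7
Reactants: 10 methyl (4R,5E,9Z)-4-hydroxy-10-iodo-6-methylundeca-5,9-dien-2-ynoate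
Product: 11 methyl (4S)-4-hydroxy-4-[(2R,3R)-3-[(3Z)-4-iodopent-3-en-1-yl]-3-methyloxiran-2-yl]but-2-ynoate
Conditions: mCPBA (1.1 equiv), NaHCO3, CH2Cl2, 0 °C
Reagents that add atoms: 3-chloroperoxybenzoic acid (mCPBA) OOC(=O)c1cccc(Cl)c1
Why: Hydroxyl-directed Prilezhaev epoxidation: with C6–H eclipsing the alkene to avoid A1,3 strain with the C15 methyl, the hydrogen-bonded peracid should attack the face carrying OH and give the threo (4R,5R) epoxide, while the ynoate and the iodoalkene react more slowly.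

Step 8
Reactants: 11 methyl (4S)-4-hydroxy-4-[(2R,3R)-3-[(3Z)-4-iodopent-3-en-1-yl]-3-methyloxiran-2-yl]but-2-ynoate
Product: 13 (5S)-5-[(2R,3R)-3-[(3Z)-4-iodopent-3-en-1-yl]-3-methyloxiran-2-yl]furan-2(5H)-one, via Z-hydroxy enoate 12 (not isolated)
Conditions: H2 (1 atm), Pd/CaCO3 poisoned with Pb(OAc)2 (Lindlar catalyst), quinoline, EtOAc, rt; then SiO2, CH2Cl2
Reagents that add atoms: none
Why: Lindlar semi-hydrogenation (syn addition of H2) should give the Z γ-hydroxy enoate, which lactonises to the butenolide (ring B) with C6 unchanged.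

Step 9
Reactants: 13 (5S)-5-[(2R,3R)-3-[(3Z)-4-iodopent-3-en-1-yl]-3-methyloxiran-2-yl]furan-2(5H)-one
Product: 14 (4R,5S)-4-ethenyl-5-[(2R,3R)-3-[(3Z)-4-iodopent-3-en-1-yl]-3-methyloxiran-2-yl]oxolan-2-one
Conditions: CH2=CHMgBr (1.5 equiv), CuBr·SMe2 (20 mol%), THF/Me2S, −78 °C; aq NH4Cl
Reagents that add atoms: vinylmagnesium bromide C=C[Mg]Br
Why: Copper-catalysed conjugate addition to a 5-substituted butenolide should deliver the vinyl group (C8, C9) anti to the C6 substituent, setting C7 and the trans lactone; the hindered alkenyl iodide should not exchange at −78 °C.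

Step 10
Reactants: 14 (4R,5S)-4-ethenyl-5-[(2R,3R)-3-[(3Z)-4-iodopent-3-en-1-yl]-3-methyloxiran-2-yl]oxolan-2-one
Product: 16 (4R,5S)-4-[(1R)-1,2-bis(4,4,5,5-tetramethyl-1,3,2-dioxaborolan-2-yl)ethyl]-5-[(2R,3R)-3-[(3Z)-4-iodopent-3-en-1-yl]-3-methyloxiran-2-yl]oxolan-2-one, via bis(neopentylglycol boronate) 15 (not isolated)
Conditions: B2(neo)2 (1.5 equiv), 6-O-TBS-1,2-dideoxyglucopyranose (trans-diol catalyst, 10 mol%, its handedness selected for the 8R product), DBU (10 mol%), THF, 60 °C; then pinacol (4 equiv), rt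
Reagents that add atoms: bis(neopentyl glycolato)diboron CC1(C)COB(OC1)B1OCC(C)(C)CO1; pinacol CC(C)(O)C(C)(C)O
Why: Transition-metal-free, glycol-catalysed enantioselective 1,2-diboration of a terminal alkene adds both boron atoms syn to one face of the vinyl group, which should set C8 (R) under catalyst control while the iodoalkene, epoxide and lactone stay inert; pinacol exchange gives the robust bis(pinacol) ester.

Step 11
Reactants: 16 (4R,5S)-4-[(1R)-1,2-bis(4,4,5,5-tetramethyl-1,3,2-dioxaborolan-2-yl)ethyl]-5-[(2R,3R)-3-[(3Z)-4-iodopent-3-en-1-yl]-3-methyloxiran-2-yl]oxolan-2-one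
Product: 17 (1(10)Z,4R,5R,6S,7R,8R)-4,5-epoxy-8-(4,4,5,5-tetramethyl-1,3,2-dioxaborolan-2-yl)-13-norgermacr-1(10)-en-12,6-olide
Conditions: Pd(OAc)2 (10 mol%), RuPhos (12 mol%), K3PO4 (3 equiv), THF/H2O 10:1, 65 °C, 16 added over 12 h to 2 mM; work-up at pH 5
Reagents that add atoms: none
Why: Zerovalent palladium (RuPhos) inserts into the C10–I bond with retention of the Z geometry, the primary C9–B bond is transmetalated after activation by hydroxide/phosphate (assisted by the neighbouring C8 boronate), and reductive elimination from the eleven-membered palladacycle forms C9–C10. The closest known reaction types are the Suzuki–Miyaura coupling of vicinal bis(boronates) with alkenyl halides at the primary carbon and the B-alkyl Suzuki–Miyaura ring closure of medium-sized carbocycles. The ten-membered carbocycle (ring A) is closed by an intramolecular C(sp3)–C(sp2) coupling in which C9 and the C1=C10 alkene both end up endocyclic, trans-fused onto the preformed lactone (ring B). No stereocentre is created: C8 (step 10) keeps its configuration because the secondary C–B bond is not touched, and the Z alkene (step 3) is carried through stereoretentive oxidative addition and reductive elimination. The step needs primary-over-secondary C–B selectivity (steric difference plus boronate assistance), ring closure over oligomerisation (slow addition to 2 mM; the cis alkene, the epoxide and the lactone bend the chain so that C9 and C10 can meet) and reductive elimination over β-hydride elimination (bulky biaryl phosphine). Boron on C8 acts as a masked hydroxyl that puts no β-oxygen next to the metal-bearing carbon, and any lactone opened by the base should close again at pH 5 because C6–OH is then the only free hydroxyl.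

Step 12
Reactants: 17 (1(10)Z,4R,5R,6S,7R,8R)-4,5-epoxy-8-(4,4,5,5-tetramethyl-1,3,2-dioxaborolan-2-yl)-13-norgermacr-1(10)-en-12,6-olide
Product: 18 (1(10)Z,4R,5R,6S,7R,8R)-4,5-epoxy-8-hydroxy-13-norgermacr-1(10)-en-12,6-olide
Conditions: NaBO3·4H2O, THF/H2O 1:1, 0 °C to rt
Reagents that add atoms: sodium perborate [Na+].[O-]OB=O
Why: Oxidation of the secondary C–B bond by perborate proceeds by 1,2-migration of carbon to oxygen with retention, so C8–OH should appear with the configuration set in step 10 under conditions mild enough for lactone and epoxide.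

Step 13
Reactants: 18 (1(10)Z,4R,5R,6S,7R,8R)-4,5-epoxy-8-hydroxy-13-norgermacr-1(10)-en-12,6-olide
Product: 21 (1(10)Z,4R,5R,6S,7R,8R)-4,5-epoxy-8-hydroxygermacra-1(10),11(13)-dien-12,6-olide, via Mannich base 19 (not isolated), via methiodide 20 (not isolated)
Conditions: LiN(i-Pr)2 (2.5 equiv), THF, −78 °C; CH2=NMe2+ I−, −78 to 0 °C; MeI, CH2Cl2/MeOH, rt; aq NaHCO3, rt
Reagents that add atoms: dimethylmethyleneiminium iodide (Eschenmoser's salt) C=[N+](C)C.[I-]; iodomethane CI (its methyl is carried only in intermediate 20)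
Why: α-Methylenation of a γ-lactone by Mannich reaction of the alkoxide–enolate dianion with Eschenmoser's salt, N-quaternisation and base-induced elimination should install C13; the transient C11 stereocentre (aminomethyl trans to C8) is removed in the elimination.

Step 14
Reactants: 22 (tert-butyldimethylsilyloxy)acetaldehyde; 23 ethyl 2-(triphenylphosphoranylidene)propanoate
Product: 24 ethyl (2E)-4-(tert-butyldimethylsilyloxy)-2-methylbut-2-enoate
Conditions: CH2Cl2, rt
Reagents that add atoms: none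
Why: Wittig olefination with a stabilised α-methyl ylide should give the E trisubstituted enoate of the side chain.

Step 15
Reactants: 24 ethyl (2E)-4-(tert-butyldimethylsilyloxy)-2-methylbut-2-enoate
Product: 25 (2E)-4-(tert-butyldimethylsilyloxy)-2-methylbut-2-enoic acid
Conditions: LiOH, THF/MeOH/H2O, rt; then cold 1 M HCl to pH 4
Reagents that add atoms: lithium hydroxide [Li+].[OH-]
Why: Saponification of the ethyl ester should leave the primary silyl ether and the E alkene intact.

Step 16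
Reactants: 21 (1(10)Z,4R,5R,6S,7R,8R)-4,5-epoxy-8-hydroxygermacra-1(10),11(13)-dien-12,6-olide; 25 (2E)-4-(tert-butyldimethylsilyloxy)-2-methylbut-2-enoic acid
Product: 27 (1(10)Z,4R,5R,6S,7R,8R)-8-[(2E)-4-(tert-butyldimethylsilyloxy)-2-methylbut-2-enoyloxy]-4,5-epoxygermacra-1(10),11(13)-dien-12,6-olide, via mixed anhydride 26 (not isolated)
Conditions: 25, 2,4,6-trichlorobenzoyl chloride, Et3N, toluene, rt; then 21, DMAP, rt
Reagents that add atoms: 2,4,6-trichlorobenzoyl chloride ClC(=O)c1c(Cl)cc(Cl)cc1Cl (its atoms are carried only in intermediate 26)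
Why: Yamaguchi esterification should acylate the hindered secondary C8–OH with retention at C8, and the E (tiglate-type) geometry is the stable one under DMAP.

Step 17
Reactants: 27 (1(10)Z,4R,5R,6S,7R,8R)-8-[(2E)-4-(tert-butyldimethylsilyloxy)-2-methylbut-2-enoyloxy]-4,5-epoxygermacra-1(10),11(13)-dien-12,6-olide
Product: 28 (1(10)Z,4R,5R,6S,7R,8R)-4,5-epoxy-8-[(2E)-4-hydroxy-2-methylbut-2-enoyloxy]germacra-1(10),11(13)-dien-12,6-olide (target)
Conditions: HF·pyridine, excess pyridine, THF, 0 °C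
Reagents that add atoms: none
Why: Buffered fluoride desilylation of the primary allylic silyl ether should spare the trisubstituted epoxide, the two acrylate units and the ester.

**Compound list**

1 | geranyl acetate, (2E)-3,7-dimethylocta-2,6-dien-1-yl acetate | CC(=O)OC/C=C(\C)CCC=C(C)C | starting material
2 | (2E)-5-(3,3-dimethyloxiran-2-yl)-3-methylpent-2-en-1-yl acetate (racemic oxirane) | CC(=O)OC/C=C(\C)CCC1OC1(C)C | intermediate
3 | (2E)-3-methyl-6-oxohex-2-en-1-yl acetate | CC(=O)OC/C=C(\C)CCC=O | intermediate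
4 | ethyltriphenylphosphonium iodide | CC[P+](c1ccccc1)(c1ccccc1)c1ccccc1.[I-] | starting material
5 | (1-iodoethyl)triphenylphosphonium iodide | CC(I)[P+](c1ccccc1)(c1ccccc1)c1ccccc1.[I-] | intermediate (not isolated)
6 | (2E,6Z)-7-iodo-3-methylocta-2,6-dien-1-yl acetate | CC(=O)OC/C=C(\C)CC/C=C(/C)I | intermediate
7 | (2E,6Z)-7-iodo-3-methylocta-2,6-dien-1-ol | OC/C=C(\C)CC/C=C(/C)I | intermediate
8 | (2E,6Z)-7-iodo-3-methylocta-2,6-dienal | O=C/C=C(\C)CC/C=C(/C)I | intermediate
9 | methyl propiolate | C#CC(=O)OC | starting material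
10 | methyl (4R,5E,9Z)-4-hydroxy-10-iodo-6-methylundeca-5,9-dien-2-ynoate | COC(=O)C#C[C@H](O)/C=C(\C)CC/C=C(/C)I | intermediate
11 | methyl (4S)-4-hydroxy-4-[(2R,3R)-3-[(3Z)-4-iodopent-3-en-1-yl]-3-methyloxiran-2-yl]but-2-ynoate | COC(=O)C#C[C@H](O)[C@H]1O[C@]1(C)CC/C=C(/C)I | intermediate
12 | methyl (2Z,4S)-4-hydroxy-4-[(2R,3R)-3-[(3Z)-4-iodopent-3-en-1-yl]-3-methyloxiran-2-yl]but-2-enoate | COC(=O)/C=C\[C@H](O)[C@H]1O[C@]1(C)CC/C=C(/C)I | intermediate (not isolated)
13 | (5S)-5-[(2R,3R)-3-[(3Z)-4-iodopent-3-en-1-yl]-3-methyloxiran-2-yl]furan-2(5H)-one | O=C1C=C[C@H](O1)[C@H]1O[C@]1(C)CC/C=C(/C)I | intermediate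
14 | (4R,5S)-4-ethenyl-5-[(2R,3R)-3-[(3Z)-4-iodopent-3-en-1-yl]-3-methyloxiran-2-yl]oxolan-2-one | O=C1C[C@H](C=C)[C@H](O1)[C@H]1O[C@]1(C)CC/C=C(/C)I | intermediate
15 | (4R,5S)-4-[(1R)-1,2-bis(5,5-dimethyl-1,3,2-dioxaborinan-2-yl)ethyl]-5-[(2R,3R)-3-[(3Z)-4-iodopent-3-en-1-yl]-3-methyloxiran-2-yl]oxolan-2-one | O=C1C[C@H]([C@H](B2OCC(C)(C)CO2)CB2OCC(C)(C)CO2)[C@H](O1)[C@H]1O[C@]1(C)CC/C=C(/C)I | intermediate (not isolated)
16 | (4R,5S)-4-[(1R)-1,2-bis(4,4,5,5-tetramethyl-1,3,2-dioxaborolan-2-yl)ethyl]-5-[(2R,3R)-3-[(3Z)-4-iodopent-3-en-1-yl]-3-methyloxiran-2-yl]oxolan-2-one | O=C1C[C@H]([C@H](B2OC(C)(C)C(C)(C)O2)CB2OC(C)(C)C(C)(C)O2)[C@H](O1)[C@H]1O[C@]1(C)CC/C=C(/C)I | intermediate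
17 | (1(10)Z,4R,5R,6S,7R,8R)-4,5-epoxy-8-(4,4,5,5-tetramethyl-1,3,2-dioxaborolan-2-yl)-13-norgermacr-1(10)-en-12,6-olide (trans-fused lactone, C11 = CH2) | C1C(=O)O[C@H]2[C@H]1[C@H](B3OC(C)(C)C(C)(C)O3)C/C(C)=C\CC[C@@]1(C)O[C@H]21 | intermediate
18 | (1(10)Z,4R,5R,6S,7R,8R)-4,5-epoxy-8-hydroxy-13-norgermacr-1(10)-en-12,6-olide | C1C(=O)O[C@H]2[C@H]1[C@H](O)C/C(C)=C\CC[C@@]1(C)O[C@H]21 | intermediate
19 | (1(10)Z,4R,5R,6S,7R,8R,11R)-13-(dimethylamino)-4,5-epoxy-8-hydroxygermacr-1(10)-en-12,6-olide (Mannich base) | CN(C)C[C@@H]1C(=O)O[C@H]2[C@H]1[C@H](O)C/C(C)=C\CC[C@@]1(C)O[C@H]21 | intermediate (not isolated)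
20 | N-methyl quaternary ammonium iodide of 19 (13-trimethylammonio lactone iodide) | C[N+](C)(C)C[C@@H]1C(=O)O[C@H]2[C@H]1[C@H](O)C/C(C)=C\CC[C@@]1(C)O[C@H]21.[I-] | intermediate (not isolated)
21 | (1(10)Z,4R,5R,6S,7R,8R)-4,5-epoxy-8-hydroxygermacra-1(10),11(13)-dien-12,6-olide | C=C1C(=O)O[C@H]2[C@H]1[C@H](O)C/C(C)=C\CC[C@@]1(C)O[C@H]21 | intermediate
22 | (tert-butyldimethylsilyloxy)acetaldehyde | CC(C)(C)[Si](C)(C)OCC=O | starting material
23 | ethyl 2-(triphenylphosphoranylidene)propanoate | CCOC(=O)C(C)=P(c1ccccc1)(c1ccccc1)c1ccccc1 | starting material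
24 | ethyl (2E)-4-(tert-butyldimethylsilyloxy)-2-methylbut-2-enoate | CCOC(=O)/C(C)=C/CO[Si](C)(C)C(C)(C)C | intermediate
25 | (2E)-4-(tert-butyldimethylsilyloxy)-2-methylbut-2-enoic acid | CC(C)(C)[Si](C)(C)OC/C=C(\C)C(O)=O | intermediate
26 | (2E)-4-(tert-butyldimethylsilyloxy)-2-methylbut-2-enoic 2,4,6-trichlorobenzoic anhydride | CC(C)(C)[Si](C)(C)OC/C=C(\C)C(=O)OC(=O)c1c(Cl)cc(Cl)cc1Cl | intermediate (not isolated)
27 | (1(10)Z,4R,5R,6S,7R,8R)-8-[(2E)-4-(tert-butyldimethylsilyloxy)-2-methylbut-2-enoyloxy]-4,5-epoxygermacra-1(10),11(13)-dien-12,6-olide | C=C1C(=O)O[C@H]2[C@H]1[C@H](OC(=O)/C(C)=C/CO[Si](C)(C)C(C)(C)C)C/C(C)=C\CC[C@@]1(C)O[C@H]21 | intermediate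
28 | (1(10)Z,4R,5R,6S,7R,8R)-4,5-epoxy-8-[(2E)-4-hydroxy-2-methylbut-2-enoyloxy]germacra-1(10),11(13)-dien-12,6-olide | C=C1C(=O)O[C@H]2[C@H]1[C@H](OC(=O)/C(C)=C/CO)C/C(C)=C\CC[C@@]1(C)O[C@H]21 | target

**Step count and risks**

Total steps: 17. Longest linear sequence: 15 (steps 1–13, then 16 and 17); the side-chain acid takes 2 steps (14, 15).

Steps most likely to fail:

1. Step 11 (ring closure). Intermolecular coupling may outrun cyclisation and give oligomers. The alkylpalladium intermediate may be lost by protodeboronation or β-hydride elimination. The aqueous base may open the lactone and allow Payne migration of the neighbouring epoxide. The fallback closes the same bond by a radical cross-electrophile mechanism without base. It sets out from 16. Both C–B bonds are oxidised with NaBO3·4H2O to the diol (4R,5S)-4-[(1S)-1,2-dihydroxyethyl]-5-[(2R,3R)-3-[(3Z)-4-iodopent-3-en-1-yl]-3-methyloxiran-2-yl]oxolan-2-one F1. Mitsunobu cyclodehydration (PPh3, DIAD, THF) activates the primary hydroxyl and should give the terminal epoxide (4R,5S)-5-[(2R,3R)-3-[(3Z)-4-iodopent-3-en-1-yl]-3-methyloxiran-2-yl]-4-[(2S)-oxiran-2-yl]oxolan-2-one F2, with C8 untouched. F2 is then cyclised reductively (NiCl2(dme), 2,2'-bipyridine, NaI, Et3N·HCl, Zn, DMPU, rt, 2 mM): iodide opens the terminal epoxide at C9, the C9 radical is captured by the alkenylnickel species at C10, and the C8 hydroxyl is released in the same operation. The route is rejoined at 18. The trisubstituted C4–C5 epoxide is the group to watch under these conditions.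

2. Step 10 (diboration). Facial selectivity at C8 may be poor if the catalyst opposes the bias of the adjacent C7 stereocentre, and turnover on the α-branched alkene may be slow. The fallback replaces reagent control by a substrate-controlled carbonyl reduction. It sets out from 14. Diboration with racemic trans-cyclohexane-1,2-diol as catalyst gives 16 together with its C8 epimer (4R,5S)-4-[(1S)-1,2-bis(4,4,5,5-tetramethyl-1,3,2-dioxaborolan-2-yl)ethyl]-5-[(2R,3R)-3-[(3Z)-4-iodopent-3-en-1-yl]-3-methyloxiran-2-yl]oxolan-2-one F3. The mixture is taken through steps 11 and 12, giving besides 17 and 18 the epimeric macrocyclic boronate (8S)-4,5-epoxy-8-(4,4,5,5-tetramethyl-1,3,2-dioxaborolan-2-yl)-13-norgermacr-1(10)-en-12,6-olide F4 and the epimeric alcohol (8S)-4,5-epoxy-8-hydroxy-13-norgermacr-1(10)-en-12,6-olide F5. The combined alcohols are oxidised (Dess–Martin periodinane, NaHCO3, CH2Cl2) to the single ketone (1(10)Z,4R,5R,6S,7S)-4,5-epoxy-8-oxo-13-norgermacr-1(10)-en-12,6-olide F6. Reduction with LiBH(s-Bu)3 in THF at −78 °C should deliver hydride from the face opposite the C7–C11 bond and return the 8R alcohol 18. The cold, fast reduction is chosen to avoid epimerisation at C7 or β-elimination of the lactone oxygen.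

3. Step 8 (semi-hydrogenation). The C–I bond may be lost by hydrogenolysis, or the alkene may be over-reduced on the palladium surface. The fallback avoids hydrogenation and sets C7 in an acyclic system. It sets out from 10. Hydroxyl-directed trans-hydroalumination (NaAlH2(OCH2CH2OCH3)2, THF, −72 °C) should give methyl (2E,4S,5E,9Z)-4-hydroxy-10-iodo-6-methylundeca-2,5,9-trienoate F7. Directed epoxidation as in step 7 (mCPBA, NaHCO3) gives methyl (2E,4S)-4-hydroxy-4-[(2R,3R)-3-[(3Z)-4-iodopent-3-en-1-yl]-3-methyloxiran-2-yl]but-2-enoate F8. Silylation (TBSOTf, 2,6-lutidine) gives methyl (2E,4S)-4-(tert-butyldimethylsilyloxy)-4-[(2R,3R)-3-[(3Z)-4-iodopent-3-en-1-yl]-3-methyloxiran-2-yl]but-2-enoate F9. Copper-catalysed addition of CH2=CHMgBr (CuI, THF, −78 °C), anti to the γ-silyloxy group, gives methyl (3R,4S)-4-(tert-butyldimethylsilyloxy)-3-ethenyl-4-[(2R,3R)-3-[(3Z)-4-iodopent-3-en-1-yl]-3-methyloxiran-2-yl]butanoate F10. Bu4NF in THF removes the silyl group and the liberated alkoxide lactonises, rejoining the route at 14.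

Further compounds
F1 | step 11 | (4R,5S)-4-[(1S)-1,2-dihydroxyethyl]-5-[(2R,3R)-3-[(3Z)-4-iodopent-3-en-1-yl]-3-methyloxiran-2-yl]oxolan-2-one | O=C1C[C@H]([C@H](O)CO)[C@H](O1)[C@H]1O[C@]1(C)CC/C=C(/C)I
F2 | step 11 | (4R,5S)-5-[(2R,3R)-3-[(3Z)-4-iodopent-3-en-1-yl]-3-methyloxiran-2-yl]-4-[(2S)-oxiran-2-yl]oxolan-2-one | O=C1C[C@H]([C@H]2CO2)[C@H](O1)[C@H]1O[C@]1(C)CC/C=C(/C)I
F3 | step 10 | (4R,5S)-4-[(1S)-1,2-bis(4,4,5,5-tetramethyl-1,3,2-dioxaborolan-2-yl)ethyl]-5-[(2R,3R)-3-[(3Z)-4-iodopent-3-en-1-yl]-3-methyloxiran-2-yl]oxolan-2-one | O=C1C[C@H]([C@@H](B2OC(C)(C)C(C)(C)O2)CB2OC(C)(C)C(C)(C)O2)[C@H](O1)[C@H]1O[C@]1(C)CC/C=C(/C)I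
F4 | step 10 | (1(10)Z,4R,5R,6S,7R,8S)-4,5-epoxy-8-(4,4,5,5-tetramethyl-1,3,2-dioxaborolan-2-yl)-13-norgermacr-1(10)-en-12,6-olide | C1C(=O)O[C@H]2[C@H]1[C@@H](B3OC(C)(C)C(C)(C)O3)C/C(C)=C\CC[C@@]1(C)O[C@H]21
F5 | step 10 | (1(10)Z,4R,5R,6S,7R,8S)-4,5-epoxy-8-hydroxy-13-norgermacr-1(10)-en-12,6-olide | C1C(=O)O[C@H]2[C@H]1[C@@H](O)C/C(C)=C\CC[C@@]1(C)O[C@H]21
F6 | step 10 | (1(10)Z,4R,5R,6S,7S)-4,5-epoxy-8-oxo-13-norgermacr-1(10)-en-12,6-olide | C1C(=O)O[C@H]2[C@H]1C(=O)C/C(C)=C\CC[C@@]1(C)O[C@H]21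
F7 | step 8 | methyl (2E,4S,5E,9Z)-4-hydroxy-10-iodo-6-methylundeca-2,5,9-trienoate | COC(=O)/C=C/[C@H](O)/C=C(\C)CC/C=C(/C)I
F8 | step 8 | methyl (2E,4S)-4-hydroxy-4-[(2R,3R)-3-[(3Z)-4-iodopent-3-en-1-yl]-3-methyloxiran-2-yl]but-2-enoate | COC(=O)/C=C/[C@H](O)[C@H]1O[C@]1(C)CC/C=C(/C)I
F9 | step 8 | methyl (2E,4S)-4-(tert-butyldimethylsilyloxy)-4-[(2R,3R)-3-[(3Z)-4-iodopent-3-en-1-yl]-3-methyloxiran-2-yl]but-2-enoate | COC(=O)/C=C/[C@H](O[Si](C)(C)C(C)(C)C)[C@H]1O[C@]1(C)CC/C=C(/C)I
F10 | step 8 | methyl (3R,4S)-4-(tert-butyldimethylsilyloxy)-3-ethenyl-4-[(2R,3R)-3-[(3Z)-4-iodopent-3-en-1-yl]-3-methyloxiran-2-yl]butanoate | COC(=O)C[C@H](C=C)[C@H](O[Si](C)(C)C(C)(C)C)[C@H]1O[C@]1(C)CC/C=C(/C)I
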